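**Retrosynthetic overview**
1. Target 49 ⇐ ring-C ketone 40: C13 (methyl axial, vinyl equatorial) by two alkylations of the C14 enolate, the second anti to the axial 8β-silyloxy group; benzoate, acetate and the two tert-butyl esters are adjusted at the end.
2. Ring C ⇐ ring B: C11–C12 by 6-endo acyl-radical closure of aldehyde 36 onto a vinyl ketone; C8–C14 and the 8β-OH by addition of lithiated methoxyallene to C8 ketone 30; 7α-O by enolate hydroxylation.
3. Ring B ⇐ ten-membered allylic lactone 16 by Ireland–Claisen ring contraction (bond C9–C10). The feature used: ring B carries three contiguous equatorial carbon branches, C4 on C5, C1 on the quaternary C10 (methyl axial) and C11 on C9, the outcome of a chair rearrangement across the macrocycle.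
4. Lactone 16 ⇐ hydroxy acid 15 (Mitsunobu closure of O–C2); C7–C8 by B-alkyl Suzuki coupling; C5 by Ir-catalysed asymmetric allylic alkylation with an isobutyrate ketene acetal.
5. Ring order: temporary ten-membered lactone (step 10), ring B (step 11), ring C (step 24).

Key step: step 11

Remark: atoms are numbered as in the target skeleton (ring B = C5–C10; ring C = C8, C9, C11–C14; C1–C2 = acetic acid arm on C10; C3–C4 = CMe2CO2H on C5); α/β refer to the usual projection with the C10 methyl β.
Assumption: in step 6 the chosen antipode of the phosphoramidite ligand is the one that gives the (3R) ester 10.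

Step 1
Reactants: 1 (E)-3-methylpent-2-en-4-yn-1-ol
Product: 2 TBS ether of 1
Conditions: TBSCl, imidazole, CH2Cl2, 0 °C to rt
Reagents that add atoms: tert-butyldimethylsilyl chloride, C[Si](C)(Cl)C(C)(C)C
Why: Silyl ether formation masks the primary allylic alcohol (O–C2) through the organometallic steps; no stereocentre is formed.

Step 2
Reactants: 2 TBS ether
Product: 4 enynol (E)-6-[(tert-butyldimethylsilyl)oxy]-4-methylhex-4-en-2-yn-1-ol, via lithium acetylide 3 (not isolated)
Conditions: n-BuLi, THF, −78 °C; (CH2O)n, −78 °C to rt; H2O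
Reagents that add atoms: formaldehyde (from paraformaldehyde), C=O
Why: Deprotonation of the terminal alkyne and 1,2-addition of the acetylide to formaldehyde (hydroxymethylation) brings in C7 as a propargylic alcohol.

Step 3
Reactants: 4 enynol
Product: 5 (2E,4E)-dienol
Conditions: NaAlH2(OCH2CH2OMe)2, THF, 0 °C to rt; aqueous work-up
Reagents that add atoms: none
Why: Alkoxide-directed trans-hydroalumination of the propargylic alcohol and protonolysis should give the E allylic alcohol, so the diene is obtained as the 2E,4E isomer.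

Step 4
Reactants: 5 dienol
Product: 6 allylic methyl carbonate
Conditions: ClCO2Me, pyridine, CH2Cl2, 0 °C
Reagents that add atoms: methyl chloroformate, COC(=O)Cl
Why: O-Acylation with the chloroformate installs the carbonate leaving group needed for allyl-metal formation.

Step 5
Reactants: 7 tert-butyl 2-methylpropanoate
Product: 9 silyl ketene acetal, via lithium enolate 8 (not isolated)
Conditions: LiN(i-Pr)2, THF, −78 °C; Me3SiCl, −78 °C to rt
Reagents that add atoms: chlorotrimethylsilane, C[Si](C)(C)Cl
Why: Ester enolisation and O-silylation give the tetrasubstituted silyl ketene acetal, which has no E/Z issue.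

Step 6
Reactants: 6 allylic carbonate, 9 silyl ketene acetal
Product: 10 tert-butyl (3R,4E)-6-[(tert-butyldimethylsilyl)oxy]-3-ethenyl-2,2,4-trimethylhex-4-enoate
Conditions: [Ir(cod)Cl]2 (2 mol %), O,O′-(1,1′-binaphthyl-2,2′-diyl) N,N-bis(1-phenylethyl)phosphoramidite (4 mol %; all-like diastereomer, as the enantiomer that delivers the (3R) ester), n-PrNH2 (activation), THF, rt
Reagents that add atoms: none
Why: Ir-catalysed asymmetric allylic alkylation: the allyl-iridium complex formed from the carbonate is attacked at its substituted terminus by the ester enolate that the released methoxide frees from 9, so the chiral ligand sets C5 (3R) and the branched product keeps a terminal vinyl group (C6=C7).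

Step 7
Reactants: 10 ester, 11 3-bromobut-3-en-1-ol
Product: 13 homoallylic alcohol with the C8 methylene, via alkylborane 12 (not isolated)
Conditions: 9-BBN dimer, THF, 0 °C to rt; then 11, Pd(dppf)Cl2 (5 mol %), 3 M aq. NaOH, THF, 60 °C
Reagents that add atoms: none
Why: Anti-Markovnikov hydroboration of the only monosubstituted alkene and B-alkyl Suzuki–Miyaura coupling with the vinyl bromide form C7–C8; C5 is not touched.

Step 8
Reactants: 13 alcohol
Product: 14 seco acid (TBS ether)
Conditions: TEMPO (cat.), PhI(OAc)2, MeCN/H2O (1:1), rt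
Reagents that add atoms: water, O
Why: Nitroxyl-catalysed oxidation of the primary alcohol through the aldehyde hydrate gives the acid under near-neutral conditions that should leave the β,γ-alkene unconjugated and the silyl ether in place.

Step 9
Reactants: 14 seco acid
Product: 15 hydroxy acid
Conditions: HF·pyridine, pyridine/THF, 0 °C to rt
Reagents that add atoms: none
Why: Fluoride cleavage of the silyl ether (desilylation) frees the allylic alcohol; the tert-butyl ester is stable to buffered HF.

Step 10
Reactants: 15 hydroxy acid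
Product: 16 ten-membered (E)-allylic lactone
Conditions: PPh3, DIAD, toluene/THF, slow addition of 15 (final 2 mM), 0 °C to rt
Reagents that add atoms: none
Why: Mitsunobu macrolactonisation activates the allylic alcohol as its oxyphosphonium ion for displacement by the carboxylate, which avoids acyl activation of the isomerisation-prone β,γ-unsaturated acid; C2 is primary, so no stereocentre is involved.

Step 11
Reactants: 16 lactone
Product: 19 ring-B acid (1S,2S,3R)-3-(1-tert-butoxy-2-methyl-1-oxopropan-2-yl)-2-ethenyl-2-methyl-6-methylidenecyclohexane-1-carboxylic acid, via silyl ketene acetal 17 (not isolated), via trimethylsilyl ester 18 (not isolated)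
Conditions: LiN(i-Pr)2, Me3SiCl, THF/DMPU (4:1), −78 °C; then rt to 65 °C; dilute aq. HCl
Reagents that add atoms: none
Why: The lactone is deprotonated at C9 (α to the carbonyl and allylic to the C8 methylene) and O-silylated to ketene acetal 17, whose C9=C11 and C1=C10 π bonds form a 1,5-diene inside the ten-membered ring; a concerted suprafacial [3,3] shift (Ireland–Claisen rearrangement) then makes C9–C10 and breaks O–C2, giving silyl ester 18 and, after hydrolysis, acid 19. The closest known reaction type is the ring-contracting Ireland–Claisen rearrangement of macrocyclic allylic lactones, the oxa analogue of the germacrene-to-elemene Cope rearrangement. Ring B closes transannularly: the tether C5–C6–C7–C8 joins the two reacting termini, so the six-membered carbocycle forms as a chair fused to the chair-like six-centre array and the macrocycle loses four ring atoms. C9 is set by the E alkene, which holds C5 pseudo-equatorial on the six-centre chair and therefore puts C11 equatorial on ring B; C10 is set by C5 together with the ketene acetal geometry, because with the bulky CMe2CO2t-Bu group equatorial on the nascent ring and C8 anti to the ring oxygen the vinyl group C1=C2 ends equatorial and the methyl axial. The step therefore needs the enolate with C8 syn to the enolate oxygen, which the dipolar cosolvent (open, non-chelated deprotonation) is chosen to favour, and rearrangement through C9 and not through the cross-conjugated methylene terminus, which is secured because only C9 can reach C10 in a six-centre array.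

Step 12
Reactants: 19 acid
Product: 20 methyl ester
Conditions: Me3SiCHN2, MeOH/toluene, 0 °C
Reagents that add atoms: (trimethylsilyl)diazomethane, C[Si](C)(C)C=[N+]=[N-]
Why: Esterification with the diazoalkane under neutral conditions should avoid conjugation of the β,γ-unsaturated acid and epimerisation at C9.

Step 13
Reactants: 20 methyl ester
Product: 21 C11 primary alcohol
Conditions: i-Bu2AlH (2.5 equiv), CH2Cl2, −78 to 0 °C; aqueous work-up
Reagents that add atoms: none
Why: Hydride reduction of the methyl ester to the alcohol; the α-quaternary tert-butyl ester is too hindered to react at low temperature.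

Step 14
Reactants: 21 alcohol
Product: 22 C11 PMB ether
Conditions: NaH, 4-methoxybenzyl chloride, Bu4NI (cat.), DMF, 0 °C to rt
Reagents that add atoms: 4-methoxybenzyl chloride, COc1ccc(CCl)cc1
Why: Williamson etherification protects O–C11 as an ether that can later be removed oxidatively in the presence of silyl ethers.

Step 15
Reactants: 22 PMB ether
Product: 23 C2 aldehyde (C10 bears CH2CHO)
Conditions: PdCl2(PhCN)2 (10 mol %), CuCl2·2H2O (10 mol %), AgNO2 (5 mol %), t-BuOH/MeNO2 (15:1), O2 (1 atm), rt
Reagents that add atoms: dioxygen, O=O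
Why: Nitrite-modified aldehyde-selective Wacker oxidation functionalises the terminal carbon of the vinyl group on quaternary C10 (anti-Markovnikov attack is favoured by the allylic quaternary centre), while the 1,1-disubstituted C8 methylene is a poor Wacker substrate.

Step 16
Reactants: 23 aldehyde
Product: 24 C2 carboxylic acid
Conditions: NaClO2, NaH2PO4, 2-methyl-2-butene, t-BuOH/H2O, rt
Reagents that add atoms: sodium chlorite, [Na+].[O-]Cl=O
Why: Pinnick oxidation takes the aldehyde to the acid, and the alkene scavenger protects the C8 methylene from hypochlorous acid.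

Step 17
Reactants: 24 acid
Product: 25 di-tert-butyl ester
Conditions: tert-butyl 2,2,2-trichloroacetimidate, cyclohexane/CH2Cl2, rt
Reagents that add atoms: tert-butyl 2,2,2-trichloroacetimidate, CC(C)(C)OC(=N)C(Cl)(Cl)Cl
Why: Catalyst-free O-alkylation of the carboxylic acid by the imidate (tert-butyl ester formation) lets both acids be freed together at the end and spares the PMB ether.

Step 18
Reactants: 25 diester
Product: 27 C8 ketone, via diol 26 (not isolated)
Conditions: OsO4 (2 mol %), NaIO4 (4 equiv), 2,6-lutidine, dioxane/H2O (3:1), rt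
Reagents that add atoms: sodium periodate (oxygen relayed by OsO4), [Na+].[O-]I(=O)(=O)=O
Why: Lemieux–Johnson oxidation (dihydroxylation, then periodate cleavage) of the only remaining alkene gives the C8 ketone without ozone, which could attack the PMB ring.

Step 19
Reactants: 27 ketone
Product: 29 7α-hydroxy ketone, via potassium enolate 28 (not isolated)
Conditions: KN(SiMe3)2, THF, −78 °C; 2-(phenylsulfonyl)-3-phenyloxaziridine, −78 °C; H2O
Reagents that add atoms: 2-(phenylsulfonyl)-3-phenyloxaziridine, O=S(=O)(c1ccccc1)N1OC1c1ccccc1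
Why: Kinetic enolate formation at the less hindered C7 and enolate oxidation by the N-sulfonyloxaziridine from the α face, the axial direction at C7, should give the axial 7α-alcohol.

Step 20
Reactants: 29 hydroxy ketone
Product: 30 7α-triethylsilyloxy ketone
Conditions: Et3SiCl, imidazole, DMF, rt
Reagents that add atoms: chlorotriethylsilane, CC[Si](Cl)(CC)CC
Why: Silylation of the secondary alcohol blocks α-ketol isomerisation and protects O7 through the basic steps.

Step 21
Reactants: 30 ketone, 31 methoxyallene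
Product: 34 α′-hydroxy vinyl ketone (8β-OH), via 1-lithio-1-methoxyallene 32 (not isolated), via lithium alkoxide adduct 33 (not isolated)
Conditions: 31, n-BuLi, THF, −78 °C; add 30, −78 °C; H2O; then 5% aq. H2SO4, THF, 0 °C
Reagents that add atoms: water, O
Why: 1,2-Addition of the lithiated allenyl ether (an acyl-anion equivalent) to the C8 ketone from the equatorial α direction, because axial approach is blocked by the syn-axial C10 methyl, should give the axial 8β-alcohol with C14 equatorial, and enol-ether hydrolysis then unmasks the vinyl ketone.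

Step 22
Reactants: 34 PMB ether
Product: 35 C11 alcohol
Conditions: DDQ, CH2Cl2/pH 7 buffer, 0 °C to rt
Reagents that add atoms: none
Why: Oxidative cleavage of the PMB ether in wet solvent frees the C11 alcohol while the triethylsilyl ether and the enone survive.

Step 23
Reactants: 35 alcohol
Product: 36 C11 aldehyde
Conditions: 1,1,1-triacetoxy-1,1-dihydro-1,2-benziodoxol-3(1H)-one, NaHCO3, CH2Cl2, 0 °C to rt
Reagents that add atoms: none
Why: Buffered periodinane oxidation gives the aldehyde without epimerising C9 or provoking retro-aldol cleavage.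

Step 24
Reactants: 36 aldehyde
Product: 37 trans-fused ring-C 11,14-diketone
Conditions: tert-dodecanethiol (0.3 equiv), 1,1′-azobis(cyclohexanecarbonitrile) (portionwise), PhCl, 90 °C
Reagents that add atoms: none
Why: Thiol-catalysed radical-chain hydroacylation: the thiyl radical abstracts the aldehyde hydrogen and the nucleophilic C11 acyl radical closes 6-endo onto the terminal carbon of the vinyl ketone, forming C11–C12 and a trans-fused ring C because C11 and C14 are both equatorial on ring B, after which the thiol reduces the α-keto radical.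

Step 25
Reactants: 37 diketone
Product: 38 11α-alcohol
Conditions: Me4NBH(OAc)3, MeCN/AcOH (1:1), −30 °C
Reagents that add atoms: none
Why: Hydroxyl-directed reduction (Evans–Saksena type): the axial 8β-hydroxyl binds boron and delivers hydride to the axial β face of the C11 ketone, giving the equatorial 11α-alcohol, while C14, flanked by quaternary C8 and reachable only through a five-membered array, should react more slowly.

Step 26
Reactants: 38 alcohol
Product: 39 11α-benzoate
Conditions: BzCl, pyridine, DMAP (cat.), CH2Cl2, 0 °C to rt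
Reagents that add atoms: benzoyl chloride, O=C(Cl)c1ccccc1
Why: Acylation of the equatorial secondary alcohol; the hindered tertiary 8-hydroxyl should not react.

Step 27
Reactants: 39 benzoate
Product: 40 8β-trimethylsilyl ether
Conditions: Me3SiOTf, 2,6-lutidine, CH2Cl2, −78 °C
Reagents that add atoms: trimethylsilyl trifluoromethanesulfonate, C[Si](C)(C)OS(=O)(=O)C(F)(F)F
Why: Silylation of the tertiary alcohol prevents α-ketol rearrangement and alkoxide side reactions in the enolate steps and adds bulk on the β face.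

Step 28
Reactants: 40 ketone
Product: 42 13-methyl ketone (expected as a mixture of C13 epimers), via lithium enolate 41 (not isolated)
Conditions: LiN(SiMe3)2 (1.05 equiv), THF, −78 °C; MeI, −78 to −20 °C
Reagents that add atoms: iodomethane, CI
Why: Regiospecific enolate formation (C8 is quaternary, so only C13 can be deprotonated) and C-methylation; the configuration at C13 does not matter because the centre is enolised again.

Step 29
Reactants: 42 methyl ketone, 43 phenyl vinyl sulfoxide
Product: 45 13α-[2-(phenylsulfinyl)ethyl]-13β-methyl ketone, via potassium enolate 44 (not isolated)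
Conditions: KN(SiMe3)2, THF, −78 to 0 °C; 43, −78 °C to rt; H2O
Reagents that add atoms: none
Why: Michael addition of the tetrasubstituted enolate to the vinyl sulfoxide (a vinyl cation equivalent) should occur at C13 from the α face, anti to the syn-axial 8β-silyloxy group (as in alkylations anti to a syn-axial angular substituent), so the new chain becomes equatorial and the methyl axial.

Step 30
Reactants: 45 sulfoxide
Product: 46 13α-vinyl ketone
Conditions: NaHCO3, toluene, 110 °C
Reagents that add atoms: none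
Why: Thermal syn-elimination of the sulfoxide (loss of sulfenic acid) can only give the terminal alkene, the C13 vinyl group.

Step 31
Reactants: 46 bis-silyl ether
Product: 47 7α,8β-diol
Conditions: HF·pyridine, pyridine/THF, 0 °C to rt
Reagents that add atoms: none
Why: Fluoride desilylation removes both silyl ethers; the esters and the α-ketol are stable to buffered HF.

Step 32
Reactants: 47 diol
Product: 48 7α-acetate
Conditions: Ac2O, pyridine, DMAP (cat.), CH2Cl2, rt
Reagents that add atoms: acetic anhydride, CC(=O)OC(C)=O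
Why: Nucleophile-catalysed acylation of the secondary axial 7α-alcohol; the tertiary 8-alcohol is unreactive and the trans-diaxial diol cannot relay the acetyl group.

Step 33
Reactants: 48 di-tert-butyl ester
Product: 49 target diacid
Conditions: CF3CO2H/CH2Cl2 (1:4), 0 °C to rt
Reagents that add atoms: none
Why: Acidolysis of both tert-butyl esters (loss of isobutene) frees the two carboxylic acids; benzoate, acetate, the tertiary α-ketol and the vinyl group should survive.

**Compound list**
1 | (E)-3-methylpent-2-en-4-yn-1-ol | C#C/C(C)=C/CO | starting material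
2 | (E)-tert-butyldimethyl[(3-methylpent-2-en-4-yn-1-yl)oxy]silane | C#C/C(C)=C/CO[Si](C)(C)C(C)(C)C | intermediate
3 | lithium acetylide of 2 | [Li]C#C/C(C)=C/CO[Si](C)(C)C(C)(C)C | intermediate (not isolated)
4 | (E)-6-[(tert-butyldimethylsilyl)oxy]-4-methylhex-4-en-2-yn-1-ol | OCC#C/C(C)=C/CO[Si](C)(C)C(C)(C)C | intermediate
5 | (2E,4E)-6-[(tert-butyldimethylsilyl)oxy]-4-methylhexa-2,4-dien-1-ol | OC/C=C/C(C)=C/CO[Si](C)(C)C(C)(C)C | intermediate
6 | methyl (2E,4E)-6-[(tert-butyldimethylsilyl)oxy]-4-methylhexa-2,4-dien-1-yl carbonate | COC(=O)OC/C=C/C(C)=C/CO[Si](C)(C)C(C)(C)C | intermediate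
7 | tert-butyl 2-methylpropanoate | CC(C)C(=O)OC(C)(C)C | starting material
8 | lithium enolate of 7 | CC(C)=C(O[Li])OC(C)(C)C | intermediate (not isolated)
9 | [(1-tert-butoxy-2-methylprop-1-en-1-yl)oxy]trimethylsilane | CC(C)=C(OC(C)(C)C)O[Si](C)(C)C | intermediate
10 | tert-butyl (3R,4E)-6-[(tert-butyldimethylsilyl)oxy]-3-ethenyl-2,2,4-trimethylhex-4-enoate (C5 set) | C=C[C@@H](C(C)(C)C(=O)OC(C)(C)C)/C(C)=C/CO[Si](C)(C)C(C)(C)C | intermediate
11 | 3-bromobut-3-en-1-ol | OCCC(Br)=C | starting material
12 | B-alkyl-9-borabicyclo[3.3.1]nonane from 10 (boron on C7) | B1(CC[C@@H](C(C)(C)C(=O)OC(C)(C)C)/C(C)=C/CO[Si](C)(C)C(C)(C)C)C2CCCC1CCC2 | intermediate (not isolated)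
13 | tert-butyl (3R,4E)-6-[(tert-butyldimethylsilyl)oxy]-3-(5-hydroxy-3-methylidenepentyl)-2,2,4-trimethylhex-4-enoate | OCCC(=C)CC[C@@H](C(C)(C)C(=O)OC(C)(C)C)/C(C)=C/CO[Si](C)(C)C(C)(C)C | intermediate
14 | (6R,7E)-6-(1-tert-butoxy-2-methyl-1-oxopropan-2-yl)-9-[(tert-butyldimethylsilyl)oxy]-7-methyl-3-methylidenenon-7-enoic acid | OC(=O)CC(=C)CC[C@@H](C(C)(C)C(=O)OC(C)(C)C)/C(C)=C/CO[Si](C)(C)C(C)(C)C | intermediate
15 | (6R,7E)-6-(1-tert-butoxy-2-methyl-1-oxopropan-2-yl)-9-hydroxy-7-methyl-3-methylidenenon-7-enoic acid | OC(=O)CC(=C)CC[C@@H](C(C)(C)C(=O)OC(C)(C)C)/C(C)=C/CO | intermediate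
16 | tert-butyl 2-methyl-2-[(7R,8E)-8-methyl-4-methylidene-2-oxo-1-oxacyclodec-8-en-7-yl]propanoate (ten-membered lactone: C11 carbonyl, O–C2, E C1=C10, C8 methylene) | O=C1CC(=C)CC[C@@H](C(C)(C)C(=O)OC(C)(C)C)/C(C)=C/CO1 | intermediate
17 | trimethylsilyl ketene acetal of 16 (C9=C11, C8 anti to the ring oxygen) | C[Si](C)(C)O/C1=C\C(=C)CC[C@@H](C(C)(C)C(=O)OC(C)(C)C)/C(C)=C/CO1 | intermediate (not isolated)
18 | trimethylsilyl ester of 19 | C[Si](C)(C)OC(=O)[C@@H]1[C@@](C)(C=C)[C@H](C(C)(C)C(=O)OC(C)(C)C)CCC1=C | intermediate (not isolated)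
19 | (1S,2S,3R)-3-(1-tert-butoxy-2-methyl-1-oxopropan-2-yl)-2-ethenyl-2-methyl-6-methylidenecyclohexane-1-carboxylic acid (ring B; 9α-H, 10β-Me, 5α-H; all three carbon branches equatorial) | OC(=O)[C@@H]1[C@@](C)(C=C)[C@H](C(C)(C)C(=O)OC(C)(C)C)CCC1=C | intermediate
20 | methyl ester of 19 | COC(=O)[C@@H]1[C@@](C)(C=C)[C@H](C(C)(C)C(=O)OC(C)(C)C)CCC1=C | intermediate
21 | C11 primary alcohol (CO2Me of 20 reduced to CH2OH; C9, C10, C5 as in 19) | OC[C@@H]1[C@@](C)(C=C)[C@H](C(C)(C)C(=O)OC(C)(C)C)CCC1=C | intermediate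
22 | C11 4-methoxybenzyl ether of 21 | COc1ccc(COC[C@@H]2[C@@](C)(C=C)[C@H](C(C)(C)C(=O)OC(C)(C)C)CCC2=C)cc1 | intermediate
23 | C2 aldehyde (vinyl on C10 converted into CH2CHO) | COc1ccc(COC[C@@H]2[C@@](C)(CC=O)[C@H](C(C)(C)C(=O)OC(C)(C)C)CCC2=C)cc1 | intermediate
24 | C2 carboxylic acid | COc1ccc(COC[C@@H]2[C@@](C)(CC(=O)O)[C@H](C(C)(C)C(=O)OC(C)(C)C)CCC2=C)cc1 | intermediate
25 | di-tert-butyl ester (C2 and C3), C8 methylene, C11 OPMB | COc1ccc(COC[C@@H]2[C@@](C)(CC(=O)OC(C)(C)C)[C@H](C(C)(C)C(=O)OC(C)(C)C)CCC2=C)cc1 | intermediate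
26 | C8 diol (C8-OH and CH2OH; C8 epimers) | COc1ccc(COC[C@@H]2[C@@](C)(CC(=O)OC(C)(C)C)[C@H](C(C)(C)C(=O)OC(C)(C)C)CCC2(O)CO)cc1 | intermediate (not isolated)
27 | C8 ketone | COc1ccc(COC[C@@H]2[C@@](C)(CC(=O)OC(C)(C)C)[C@H](C(C)(C)C(=O)OC(C)(C)C)CCC2=O)cc1 | intermediate
28 | potassium enolate of 27 (C7=C8) | COc1ccc(COC[C@@H]2[C@@](C)(CC(=O)OC(C)(C)C)[C@H](C(C)(C)C(=O)OC(C)(C)C)CC=C2O[K])cc1 | intermediate (not isolated)
29 | 7α-hydroxy C8 ketone (OH axial) | COc1ccc(COC[C@@H]2[C@@](C)(CC(=O)OC(C)(C)C)[C@H](C(C)(C)C(=O)OC(C)(C)C)C[C@@H](O)C2=O)cc1 | intermediate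
30 | 7α-triethylsilyloxy C8 ketone | COc1ccc(COC[C@@H]2[C@@](C)(CC(=O)OC(C)(C)C)[C@H](C(C)(C)C(=O)OC(C)(C)C)C[C@@H](O[Si](CC)(CC)CC)C2=O)cc1 | intermediate
31 | methoxyallene (1-methoxypropa-1,2-diene) | COC=C=C | starting material
32 | 1-lithio-1-methoxyallene | [Li]C(OC)=C=C | intermediate (not isolated)
33 | lithium alkoxide of the C8 allenyl ether adduct (8β-O, C14 equatorial) | COc1ccc(COC[C@@H]2[C@@](C)(CC(=O)OC(C)(C)C)[C@H](C(C)(C)C(=O)OC(C)(C)C)C[C@@H](O[Si](CC)(CC)CC)[C@@]2(O[Li])C(OC)=C=C)cc1 | intermediate (not isolated)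
34 | α′-hydroxy vinyl ketone (8β-OH, C14 ketone, C13=C12 vinyl, 7α-OTES, C11 OPMB) | COc1ccc(COC[C@@H]2[C@@](C)(CC(=O)OC(C)(C)C)[C@H](C(C)(C)C(=O)OC(C)(C)C)C[C@@H](O[Si](CC)(CC)CC)[C@@]2(O)C(=O)C=C)cc1 | intermediate
35 | C11 alcohol of 34 | OC[C@@H]1[C@@](C)(CC(=O)OC(C)(C)C)[C@H](C(C)(C)C(=O)OC(C)(C)C)C[C@@H](O[Si](CC)(CC)CC)[C@@]1(O)C(=O)C=C | intermediate
36 | C11 aldehyde | O=C[C@@H]1[C@@](C)(CC(=O)OC(C)(C)C)[C@H](C(C)(C)C(=O)OC(C)(C)C)C[C@@H](O[Si](CC)(CC)CC)[C@@]1(O)C(=O)C=C | intermediate
37 | trans-fused ring-C 11,14-diketone (8β-OH, 7α-OTES) | C1CC(=O)[C@@H]2[C@@](C)(CC(=O)OC(C)(C)C)[C@H](C(C)(C)C(=O)OC(C)(C)C)C[C@@H](O[Si](CC)(CC)CC)[C@@]2(O)C1=O | intermediate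
38 | 11α-alcohol (equatorial), 14-ketone | C1C[C@@H](O)[C@@H]2[C@@](C)(CC(=O)OC(C)(C)C)[C@H](C(C)(C)C(=O)OC(C)(C)C)C[C@@H](O[Si](CC)(CC)CC)[C@@]2(O)C1=O | intermediate
39 | 11α-benzoate | C1C[C@@H](OC(=O)c3ccccc3)[C@@H]2[C@@](C)(CC(=O)OC(C)(C)C)[C@H](C(C)(C)C(=O)OC(C)(C)C)C[C@@H](O[Si](CC)(CC)CC)[C@@]2(O)C1=O | intermediate
40 | 8β-trimethylsilyl ether of 39 | C1C[C@@H](OC(=O)c3ccccc3)[C@@H]2[C@@](C)(CC(=O)OC(C)(C)C)[C@H](C(C)(C)C(=O)OC(C)(C)C)C[C@@H](O[Si](CC)(CC)CC)[C@@]2(O[Si](C)(C)C)C1=O | intermediate
41 | lithium enolate of 40 (C13=C14) | [Li]OC1=CC[C@@H](OC(=O)c3ccccc3)[C@@H]2[C@@](C)(CC(=O)OC(C)(C)C)[C@H](C(C)(C)C(=O)OC(C)(C)C)C[C@@H](O[Si](CC)(CC)CC)[C@@]12O[Si](C)(C)C | intermediate (not isolated)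
42 | 13-methyl ketone (C13 epimers) | CC1C[C@@H](OC(=O)c3ccccc3)[C@@H]2[C@@](C)(CC(=O)OC(C)(C)C)[C@H](C(C)(C)C(=O)OC(C)(C)C)C[C@@H](O[Si](CC)(CC)CC)[C@@]2(O[Si](C)(C)C)C1=O | intermediate
43 | phenyl vinyl sulfoxide | C=CS(=O)c1ccccc1 | starting material
44 | potassium enolate of 42 | [K]OC1=C(C)C[C@@H](OC(=O)c3ccccc3)[C@@H]2[C@@](C)(CC(=O)OC(C)(C)C)[C@H](C(C)(C)C(=O)OC(C)(C)C)C[C@@H](O[Si](CC)(CC)CC)[C@@]12O[Si](C)(C)C | intermediate (not isolated)
45 | 13α-[2-(phenylsulfinyl)ethyl]-13β-methyl ketone (sulfur epimers) | O=S(CC[C@@]1(C)C[C@@H](OC(=O)c3ccccc3)[C@@H]2[C@@](C)(CC(=O)OC(C)(C)C)[C@H](C(C)(C)C(=O)OC(C)(C)C)C[C@@H](O[Si](CC)(CC)CC)[C@@]2(O[Si](C)(C)C)C1=O)c1ccccc1 | intermediate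
46 | 13α-vinyl-13β-methyl ketone, 7α-OTES, 8β-OTMS, 11α-OBz, di-tert-butyl ester | C=C[C@@]1(C)C[C@@H](OC(=O)c3ccccc3)[C@@H]2[C@@](C)(CC(=O)OC(C)(C)C)[C@H](C(C)(C)C(=O)OC(C)(C)C)C[C@@H](O[Si](CC)(CC)CC)[C@@]2(O[Si](C)(C)C)C1=O | intermediate
47 | 7α,8β-diol | C=C[C@@]1(C)C[C@@H](OC(=O)c3ccccc3)[C@@H]2[C@@](C)(CC(=O)OC(C)(C)C)[C@H](C(C)(C)C(=O)OC(C)(C)C)C[C@@H](O)[C@@]2(O)C1=O | intermediate
48 | 7α-acetate, di-tert-butyl ester of the target | C=C[C@@]1(C)C[C@@H](OC(=O)c3ccccc3)[C@@H]2[C@@](C)(CC(=O)OC(C)(C)C)[C@H](C(C)(C)C(=O)OC(C)(C)C)C[C@@H](OC(C)=O)[C@@]2(O)C1=O | intermediate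
49 | target diacid (7α-OAc, 8β-OH, 11α-OBz, 13β-Me, 13α-vinyl, 14-oxo; C2 and C3 carboxylic acids) | C=C[C@@]1(C)C[C@@H](OC(=O)c2ccccc2)[C@@H]2[C@@](C)(CC(=O)O)[C@H](C(C)(C)C(=O)O)C[C@@H](OC(C)=O)[C@@]2(O)C1=O | target

**Totals**
Total step count: 33. Longest linear sequence: 32 steps (steps 1–4 and 6–33, from 1; step 5 prepares 9).

**Steps most likely to fail**

1. Step 11. Enolisation inside the macrocycle may give the ketene acetal with C8 syn to the ring oxygen. The chair rearrangement would then place the vinyl group axial on C10, an error that cannot be corrected later (C9, by contrast, becomes epimerisable once C8 is a ketone). The fallback locks the enolate geometry by chelation and closes the macrocycle differently. It sets out from 10 and comes back at 20. Linear-selective hydroformylation of the vinyl group (Rh(acac)(CO)2, wide-bite-angle bisphosphite, CO/H2) would give the C8 aldehyde F1. SnCl2-catalysed insertion of tert-butyl diazoacetate (Roskamp reaction) would give the β-keto tert-butyl ester F2, and HF·pyridine the hydroxy β-keto ester F3. Thermolysis at high dilution (toluene, 110 °C; acylketene formation and trapping by the allylic alcohol) would give the β-keto lactone F4. With 2.2 equivalents of LiN(i-Pr)2 the lithium-chelated dianion of F4 holds C8 anti to the ring oxygen; its ester-enolate Carroll rearrangement should give the β-keto acid F5, which is esterified cold with Me3SiCHN2 to the β-keto methyl ester F6. Methylenation of the ketone under non-basic conditions (Zn, CH2Br2, TiCl4) returns the route at 20.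

2. Step 10. Intermolecular esterification to oligomers, or SN2′ attack and elimination at the activated allylic position, may outrun closure of the ten-membered ring. The fallback forms the ester bond first and closes the ring by C–C coupling. It sets out from 10 and comes back at 16. HF·pyridine would give the allylic alcohol F7. This is esterified (DIC, cat. DMAP, 0 °C) with 3-bromobut-3-enoic acid F8, made from 11 with CrO3/H2SO4, to give the bromo ester F9. Hydroboration of the vinyl group with 9-BBN would give the alkylborane F10. Intramolecular B-alkyl Suzuki–Miyaura coupling (Pd(dppf)Cl2, AsPh3, Cs2CO3, DMF/THF/H2O, slow addition) then forms C7–C8 and gives 16.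

3. Step 24. Conjugate addition of the thiol to the vinyl ketone, short radical chains, or decarbonylation of the hindered acyl radical may compete with closure. The fallback generates the same acyl radical from a preformed acyl selenide under tin hydride chain conditions. It sets out from 36 and comes back at 37. Pinnick oxidation would give the acid F11, and (PhSe)2/PBu3 the Se-phenyl selenoester F12. Slow addition of Bu3SnH with a radical initiator (benzene, 80 °C) should then give 37 by the same 6-endo closure.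

**Further compounds**
F1 | step 11 | C8 aldehyde from hydroformylation of 10 | O=CCC[C@@H](C(C)(C)C(=O)OC(C)(C)C)/C(C)=C/CO[Si](C)(C)C(C)(C)C
F2 | step 11 | β-keto tert-butyl ester (C8 ketone, C11 ester), TBS ether | CC(C)(C)OC(=O)CC(=O)CC[C@@H](C(C)(C)C(=O)OC(C)(C)C)/C(C)=C/CO[Si](C)(C)C(C)(C)C
F3 | step 11 | hydroxy β-keto tert-butyl ester | CC(C)(C)OC(=O)CC(=O)CC[C@@H](C(C)(C)C(=O)OC(C)(C)C)/C(C)=C/CO
F4 | step 11 | ten-membered β-keto lactone (C8 ketone in place of the methylene of 16) | O=C1CC(=O)CC[C@@H](C(C)(C)C(=O)OC(C)(C)C)/C(C)=C/CO1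
F5 | step 11 | ring-B β-keto acid (C8 ketone analogue of 19) | OC(=O)[C@@H]1[C@@](C)(C=C)[C@H](C(C)(C)C(=O)OC(C)(C)C)CCC1=O
F6 | step 11 | ring-B β-keto methyl ester | COC(=O)[C@@H]1[C@@](C)(C=C)[C@H](C(C)(C)C(=O)OC(C)(C)C)CCC1=O
F7 | step 10 | allylic alcohol from 10 | C=C[C@@H](C(C)(C)C(=O)OC(C)(C)C)/C(C)=C/CO
F8 | step 10 | 3-bromobut-3-enoic acid | OC(=O)CC(Br)=C
F9 | step 10 | 3-bromobut-3-enoate of F7 | C=C[C@@H](C(C)(C)C(=O)OC(C)(C)C)/C(C)=C/COC(=O)CC(Br)=C
F10 | step 10 | B-alkyl-9-borabicyclo[3.3.1]nonane from F9 | B1(CC[C@@H](C(C)(C)C(=O)OC(C)(C)C)/C(C)=C/COC(=O)CC(Br)=C)C2CCCC1CCC2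
F11 | step 24 | C11 carboxylic acid from 36 | OC(=O)[C@@H]1[C@@](C)(CC(=O)OC(C)(C)C)[C@H](C(C)(C)C(=O)OC(C)(C)C)C[C@@H](O[Si](CC)(CC)CC)[C@@]1(O)C(=O)C=C
F12 | step 24 | Se-phenyl selenoester of F11 | O=C([Se]c1ccccc1)[C@@H]1[C@@](C)(CC(=O)OC(C)(C)C)[C@H](C(C)(C)C(=O)OC(C)(C)C)C[C@@H](O[Si](CC)(CC)CC)[C@@]1(O)C(=O)C=C
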